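**Plan**

- Locants: O1, C2 (4-hydroxyphenyl), C3 (C9H2OAc arm), C4 (C7'H(OAc)-anisyl arm), C5 (ring CH2). The target reads 2R,3S,4R,7'S, with 2,3-trans and 3,4-trans substituents.
- Cuts, in order: the O-acetyl bonds; C7'–H and C7'–aryl (back to ketone, Weinreb amide and aryl Grignard); a second ester restored on C4; finally O1–C2 and C4–C5 together. This leaves formaldehyde and a cyclopropane in which C2 is bonded to C4.
- Enabling feature: ring atom C2 is benzylic to a para-oxygenated arene and stabilises a cation. Ring atom C4 tolerates a geminal diester and stabilises an anion. Ring atom C5, between O1 and C4, has no substituent, so O1=C5 is a formaldehyde unit and C2–C3–C4 is a 1,3-dipole that a donor–acceptor cyclopropane can store.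
- Forward order: enal, temporary three-membered ring, oxolane ring by (3+2) annulation, loss of one ester, anisyl ketone at C4, carbinol, deprotection and acetylation.
- Stereochemistry: C3 comes from iminium catalysis with an (R)-diarylprolinol silyl ether. C2 is set by equilibration against C3 during the annulation. C4 is set by equilibration of the enolisable ester against C3. C7' is set by Felkin–Anh hydride delivery to the ketone.

Key step: step 5

Remark: benzyl on the phenol and TBDPS on the C9 hydroxyl are chosen as spectator groups because both must pass through Sn(OTf)2 and hot wet DMSO; all five starting materials are taken as catalogue compounds.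

Step 1
Reactants: 1 4-(benzyloxy)benzaldehyde; 2 2-(triphenylphosphoranylidene)acetaldehyde
Product: 3 (E)-3-[4-(benzyloxy)phenyl]prop-2-enal
Conditions: toluene, 80 °C, 2 as the limiting component
Reagents that add atoms: none
Why: Wittig olefination with a stabilised formyl ylide is reliably E-selective on aromatic aldehydes, and keeping the ylide limiting suppresses a second homologation of the enal.

Step 2
Reactants: 3 (E)-3-[4-(benzyloxy)phenyl]prop-2-enal; 4 dimethyl bromomalonate
Product: 5 dimethyl (2R,3S)-2-[4-(benzyloxy)phenyl]-3-formylcyclopropane-1,1-dicarboxylate (aryl and formyl trans)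
Conditions: (R)-2-[diphenyl(trimethylsilyloxy)methyl]pyrrolidine (20 mol%), 2,6-lutidine, CH2Cl2, 0 °C to rt
Reagents that add atoms: none
Why: In this iminium–enamine Michael-initiated ring closure the CPh2OTMS group of the (R)-catalyst blocks one face of the (E)-iminium, so bromomalonate adds to the open face of the β-carbon (aryl carbon R), and the derived enamine displaces bromide in a 3-exo-tet closure that places formyl trans to aryl (formyl carbon S, the future C3).

Step 3
Reactants: 5 dimethyl (2R,3S)-2-[4-(benzyloxy)phenyl]-3-formylcyclopropane-1,1-dicarboxylate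
Product: 6 dimethyl (2R,3S)-2-[4-(benzyloxy)phenyl]-3-(hydroxymethyl)cyclopropane-1,1-dicarboxylate
Conditions: NaBH4, MeOH, −10 °C, short contact time
Reagents that add atoms: none
Why: Borohydride reduction takes the aldehyde chemoselectively over the esters without touching a stereocentre, and the low temperature and short contact keep the new alcohol from lactonising onto the cis ester.

Step 4
Reactants: 6 dimethyl (2R,3S)-2-[4-(benzyloxy)phenyl]-3-(hydroxymethyl)cyclopropane-1,1-dicarboxylate
Product: 7 dimethyl (2R,3S)-2-[4-(benzyloxy)phenyl]-3-{[(tert-butyldiphenylsilyl)oxy]methyl}cyclopropane-1,1-dicarboxylate (trans)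
Conditions: TBDPSCl, imidazole, CH2Cl2, 0 °C to rt
Reagents that add atoms: tert-butyl(chloro)diphenylsilane (TBDPSCl), CC(C)(C)[Si](Cl)(c1ccccc1)c1ccccc1
Why: Imidazole-promoted silylation of a primary alcohol is routine, and TBDPS is picked because it resists Lewis acid and hot aqueous DMSO and adds bulk next to the future C2.

Step 5
Reactants: 7 dimethyl (2R,3S)-2-[4-(benzyloxy)phenyl]-3-{[(tert-butyldiphenylsilyl)oxy]methyl}cyclopropane-1,1-dicarboxylate; 8 formaldehyde (charged as dried paraformaldehyde)
Product: 9 dimethyl (2R,3S)-2-[4-(benzyloxy)phenyl]-3-{[(tert-butyldiphenylsilyl)oxy]methyl}oxolane-4,4-dicarboxylate (2,3-trans)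
Conditions: Sn(OTf)2 (20 mol%), (CH2O)n (5 equiv), 4 Å MS, ClCH2CH2Cl, rt then 40 °C, held until the C2 epimer composition no longer changes
Reagents that add atoms: none
Why: Two-point binding of Sn(OTf)2 to the malonate carbonyls polarises 7 until, with the push of the para-benzyloxy group, its C2–C4 bond breaks heterolytically into a benzylic cation paired with a tin enolate; an oxygen of formaldehyde (free monomer, or a polyoxymethylene chain oxygen that then sheds its chain) bonds to C2 (O1–C2), and the enolate carbon C4 attacks the resulting O1=C5H2 oxocarbenium carbon (C4–C5). The closest known reaction type is the Lewis acid-catalysed (3+2) annulation of 2-arylcyclopropane-1,1-diesters, 2,3-disubstituted members included, with aromatic and aliphatic aldehydes, of which formaldehyde is simply the smallest and least used member. The oxolane closes in a 5-(enolexo)-endo-trig aldol mode, formally unfavourable yet the normal course of this annulation because a cationic C=O acceptor tolerates the acute approach angle. Under kinetic control such openings are SN2-like and invert the donor carbon, which from a trans cyclopropane would lead to the 2,3-cis ring, so the step is run on purpose under equilibrating conditions: with a para-alkoxyphenyl donor the cyclopropane re-closes reversibly at C2, the O1–C2 bond forms reversibly before ring closure, and the same Lewis acid re-ionises C2–O1 of the product. The one new stereocentre, C2, is therefore fixed by thermodynamic control from C3, whose CH2OTBDPS arm, buttressed by the quaternary C4, drives the aryl group to the opposite ring face (2R, 2,3-trans) whichever C2 epimer forms first. The step needs cleavage of C2–C4 rather than C3–C4 and an untouched C3, which the substrate secures because only C2 carries a cation-stabilising aryl group and C3 never belongs to the ionised centre, while benzyl and TBDPS withstand the triflate.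

Step 6
Reactants: 9 dimethyl (2R,3S)-2-[4-(benzyloxy)phenyl]-3-{[(tert-butyldiphenylsilyl)oxy]methyl}oxolane-4,4-dicarboxylate
Product: 10 methyl (2R,3S,4R)-2-[4-(benzyloxy)phenyl]-3-{[(tert-butyldiphenylsilyl)oxy]methyl}oxolane-4-carboxylate (all-trans)
Conditions: LiCl, H2O, DMSO, 150 °C
Reagents that add atoms: none
Why: In the Krapcho dealkoxycarbonylation chloride demethylates one ester, CO2 leaves and the ester enolate is protonated, and C4 is set under thermodynamic control because the remaining enolisable ester equilibrates in the hot, faintly basic medium to the isomer with CO2Me trans to the C3 arm.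

Step 7
Reactants: 10 methyl (2R,3S,4R)-2-[4-(benzyloxy)phenyl]-3-{[(tert-butyldiphenylsilyl)oxy]methyl}oxolane-4-carboxylate
Product: 11 (2R,3S,4R)-2-[4-(benzyloxy)phenyl]-3-{[(tert-butyldiphenylsilyl)oxy]methyl}-N-methoxy-N-methyloxolane-4-carboxamide
Conditions: MeONHMe·HCl, i-PrMgCl, THF, −20 to 0 °C
Reagents that add atoms: N,O-dimethylhydroxylamine hydrochloride, CNOC.Cl
Why: Weinreb amide formation by attack of the chloromagnesium amide on a methyl ester is standard, and any enolisation at C4 falls back to the favoured 3,4-trans isomer.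

Step 8
Reactants: 11 (2R,3S,4R)-2-[4-(benzyloxy)phenyl]-3-{[(tert-butyldiphenylsilyl)oxy]methyl}-N-methoxy-N-methyloxolane-4-carboxamide; 12 4-methoxyphenylmagnesium bromide (THF solution)
Product: 13 [(2R,3S,4R)-2-[4-(benzyloxy)phenyl]-3-{[(tert-butyldiphenylsilyl)oxy]methyl}oxolan-4-yl](4-methoxyphenyl)methanone
Conditions: THF, 0 °C; sat. aq NH4Cl
Reagents that add atoms: none
Why: Grignard addition to a Weinreb amide halts at the magnesium-chelated tetrahedral adduct, so the aryl ketone appears only on work-up and over-addition is avoided.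

Step 9
Reactants: 13 [(2R,3S,4R)-2-[4-(benzyloxy)phenyl]-3-{[(tert-butyldiphenylsilyl)oxy]methyl}oxolan-4-yl](4-methoxyphenyl)methanone
Product: 14 (S)-[(2R,3S,4R)-2-[4-(benzyloxy)phenyl]-3-{[(tert-butyldiphenylsilyl)oxy]methyl}oxolan-4-yl](4-methoxyphenyl)methanol
Conditions: LiBH(s-Bu)3 (L-Selectride), THF, −78 °C; H2O quench
Reagents that add atoms: none
Why: In this Felkin–Anh-controlled reduction by a bulky borohydride the branched ring carbon C3 stands anti to the incoming hydride and C5H2–O1 sits next to the carbonyl oxygen, so hydride reaches the Re face of C7' and gives the 7'S carbinol, and a lithium chelate between the ketone oxygen and O1 would expose the same face.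

Step 10
Reactants: 14 (S)-[(2R,3S,4R)-2-[4-(benzyloxy)phenyl]-3-{[(tert-butyldiphenylsilyl)oxy]methyl}oxolan-4-yl](4-methoxyphenyl)methanol
Product: 15 4-[(2R,3S,4R)-3-{[(tert-butyldiphenylsilyl)oxy]methyl}-4-[(S)-hydroxy(4-methoxyphenyl)methyl]oxolan-2-yl]phenol
Conditions: H2 (1 atm), 10% Pd/C, EtOAc, rt, stopped once 14 is consumed
Reagents that add atoms: none
Why: Catalytic hydrogenolysis cleaves an aryl benzyl ether much faster than the ring C2–O1 bond or a free benzylic carbinol under neutral aprotic conditions, and it is done before acetylation because a benzylic acetate would be far more prone to reduction.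

Step 11
Reactants: 15 4-[(2R,3S,4R)-3-{[(tert-butyldiphenylsilyl)oxy]methyl}-4-[(S)-hydroxy(4-methoxyphenyl)methyl]oxolan-2-yl]phenol
Product: 16 4-[(2R,3S,4R)-3-(hydroxymethyl)-4-[(S)-hydroxy(4-methoxyphenyl)methyl]oxolan-2-yl]phenol
Conditions: TBAF, THF, 0 °C to rt
Reagents that add atoms: none
Why: Fluoride-driven desilylation frees the primary alcohol under non-acidic conditions, so the two ionisable benzylic centres C2 and C7' keep their configuration.

Step 12
Reactants: 16 4-[(2R,3S,4R)-3-(hydroxymethyl)-4-[(S)-hydroxy(4-methoxyphenyl)methyl]oxolan-2-yl]phenol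
Product: 17 4-[(2R,3S,4R)-3-(acetoxymethyl)-4-[(S)-acetoxy(4-methoxyphenyl)methyl]oxolan-2-yl]phenyl acetate
Conditions: Ac2O, pyridine, DMAP (cat.), CH2Cl2, 0 °C to rt
Reagents that add atoms: acetic anhydride, CC(=O)OC(C)=O
Why: Exhaustive DMAP-catalysed acylation esterifies the phenol, the primary alcohol and the secondary benzylic alcohol at oxygen under basic, non-ionising conditions, so no C–O bond at a stereocentre is broken.

Step 13
Reactants: 17 4-[(2R,3S,4R)-3-(acetoxymethyl)-4-[(S)-acetoxy(4-methoxyphenyl)methyl]oxolan-2-yl]phenyl acetate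
Product: 18 [(2R,3S,4R)-4-[(S)-acetoxy(4-methoxyphenyl)methyl]-2-(4-hydroxyphenyl)oxolan-3-yl]methyl acetate (CNP0231272.1)
Conditions: NH4OAc, MeOH–H2O (4:1), rt
Reagents that add atoms: none
Why: This chemoselective solvolysis of an aryl acetate works because phenoxide is by far the better leaving group, so near-neutral NH4OAc in aqueous methanol removes only that acetyl and leaves the two alkyl acetates in place.

**Compound list**

1 | 4-(benzyloxy)benzaldehyde | O=Cc1ccc(OCc2ccccc2)cc1 | starting material
2 | 2-(triphenylphosphoranylidene)acetaldehyde | O=CC=P(c1ccccc1)(c1ccccc1)c1ccccc1 | starting material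
3 | (E)-3-[4-(benzyloxy)phenyl]prop-2-enal | O=C/C=C/c1ccc(OCc2ccccc2)cc1 | intermediate
4 | dimethyl bromomalonate | COC(=O)C(Br)C(=O)OC | starting material
5 | dimethyl (2R,3S)-2-[4-(benzyloxy)phenyl]-3-formylcyclopropane-1,1-dicarboxylate | O=C[C@H]1[C@H](c2ccc(OCc3ccccc3)cc2)C1(C(=O)OC)C(=O)OC | intermediate
6 | dimethyl (2R,3S)-2-[4-(benzyloxy)phenyl]-3-(hydroxymethyl)cyclopropane-1,1-dicarboxylate | OC[C@H]1[C@H](c2ccc(OCc3ccccc3)cc2)C1(C(=O)OC)C(=O)OC | intermediate
7 | dimethyl (2R,3S)-2-[4-(benzyloxy)phenyl]-3-{[(tert-butyldiphenylsilyl)oxy]methyl}cyclopropane-1,1-dicarboxylate | CC(C)(C)[Si](c1ccccc1)(c1ccccc1)OC[C@H]1[C@H](c2ccc(OCc3ccccc3)cc2)C1(C(=O)OC)C(=O)OC | intermediate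
8 | formaldehyde (charged as paraformaldehyde) | C=O | starting material
9 | dimethyl (2R,3S)-2-[4-(benzyloxy)phenyl]-3-{[(tert-butyldiphenylsilyl)oxy]methyl}oxolane-4,4-dicarboxylate | COC(=O)C1(C(=O)OC)CO[C@@H](c2ccc(OCc3ccccc3)cc2)[C@@H]1CO[Si](c4ccccc4)(c5ccccc5)C(C)(C)C | intermediate
10 | methyl (2R,3S,4R)-2-[4-(benzyloxy)phenyl]-3-{[(tert-butyldiphenylsilyl)oxy]methyl}oxolane-4-carboxylate | COC(=O)[C@H]1CO[C@@H](c2ccc(OCc3ccccc3)cc2)[C@@H]1CO[Si](c4ccccc4)(c5ccccc5)C(C)(C)C | intermediate
11 | (2R,3S,4R)-2-[4-(benzyloxy)phenyl]-3-{[(tert-butyldiphenylsilyl)oxy]methyl}-N-methoxy-N-methyloxolane-4-carboxamide | CON(C)C(=O)[C@H]1CO[C@@H](c2ccc(OCc3ccccc3)cc2)[C@@H]1CO[Si](c4ccccc4)(c5ccccc5)C(C)(C)C | intermediate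
12 | 4-methoxyphenylmagnesium bromide | COc1ccc([Mg]Br)cc1 | starting material
13 | [(2R,3S,4R)-2-[4-(benzyloxy)phenyl]-3-{[(tert-butyldiphenylsilyl)oxy]methyl}oxolan-4-yl](4-methoxyphenyl)methanone | COc1ccc(C(=O)[C@H]2CO[C@@H](c3ccc(OCc4ccccc4)cc3)[C@@H]2CO[Si](c5ccccc5)(c6ccccc6)C(C)(C)C)cc1 | intermediate
14 | (S)-[(2R,3S,4R)-2-[4-(benzyloxy)phenyl]-3-{[(tert-butyldiphenylsilyl)oxy]methyl}oxolan-4-yl](4-methoxyphenyl)methanol | COc1ccc([C@@H](O)[C@H]2CO[C@@H](c3ccc(OCc4ccccc4)cc3)[C@@H]2CO[Si](c5ccccc5)(c6ccccc6)C(C)(C)C)cc1 | intermediate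
15 | 4-[(2R,3S,4R)-3-{[(tert-butyldiphenylsilyl)oxy]methyl}-4-[(S)-hydroxy(4-methoxyphenyl)methyl]oxolan-2-yl]phenol | COc1ccc([C@@H](O)[C@H]2CO[C@@H](c3ccc(O)cc3)[C@@H]2CO[Si](c4ccccc4)(c5ccccc5)C(C)(C)C)cc1 | intermediate
16 | 4-[(2R,3S,4R)-3-(hydroxymethyl)-4-[(S)-hydroxy(4-methoxyphenyl)methyl]oxolan-2-yl]phenol | COc1ccc([C@@H](O)[C@H]2CO[C@@H](c3ccc(O)cc3)[C@@H]2CO)cc1 | intermediate
17 | 4-[(2R,3S,4R)-3-(acetoxymethyl)-4-[(S)-acetoxy(4-methoxyphenyl)methyl]oxolan-2-yl]phenyl acetate | COc1ccc([C@@H](OC(C)=O)[C@H]2CO[C@@H](c3ccc(OC(C)=O)cc3)[C@@H]2COC(C)=O)cc1 | intermediate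
18 | [(2R,3S,4R)-4-[(S)-acetoxy(4-methoxyphenyl)methyl]-2-(4-hydroxyphenyl)oxolan-3-yl]methyl acetate | COc1ccc([C@@H](OC(C)=O)[C@H]2CO[C@@H](c3ccc(O)cc3)[C@@H]2COC(C)=O)cc1 | target

Total step count: 13. Longest linear sequence: 13 steps (from 1 to 18).

**Steps most likely to fail**

**Step 5.**
- Equilibration at C2 may stay incomplete, so the invertive, kinetic outcome persists.
- The cation may lose the C3 proton.
- Polymeric formaldehyde may fail to engage before the cyclopropane is consumed otherwise.

Fallback: the two ring bonds are made one at a time, setting out from 7. Yb(OTf)3-catalysed methanolysis opens the same C2–C4 bond. It gives the benzylic methyl ether dimethyl 2-[(2S)-1-[4-(benzyloxy)phenyl]-3-[(tert-butyldiphenylsilyl)oxy]-1-methoxypropan-2-yl]propanedioate F1, and either configuration at the benzylic carbon serves. Base-catalysed hydroxymethylation of its malonate C–H with aqueous formaldehyde (K2CO3, THF) forms C4–C5. This gives dimethyl 2-[(2S)-1-[4-(benzyloxy)phenyl]-3-[(tert-butyldiphenylsilyl)oxy]-1-methoxypropan-2-yl]-2-(hydroxymethyl)propanedioate F2. BF3·OEt2 in CH2Cl2 then ionises the benzylic ether, and the primary hydroxyl closes O1–C2 in a 5-exo-tet, SN1-type etherification under thermodynamic control. The route is rejoined at 9.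

**Step 9.** Facial selectivity of hydride delivery may be poor, or reduction of the hindered aryl ketone sluggish.

Fallback: the choice of face is handed to a catalyst instead of the substrate. Corey–Bakshi–Shibata reduction of 13 uses the methyl oxazaborolidine (the enantiomer that gives the 7'S carbinol) and BH3·SMe2 in THF, with the anisyl group in the large-group position. It should deliver hydride to the same Re face and lead directly to 14. No new compound arises (entry F0).

**Step 6.** The silyl ether may be lost, or C4 may equilibrate incompletely, during prolonged heating in wet DMSO.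

Fallback: a hydrolytic rather than a dealkylative removal of the ester, setting out from 9. One equivalent of LiOH in THF–H2O saponifies the more accessible ester, the one trans to the C3 arm. This gives the half-acid (2R,3S,4S)-2-[4-(benzyloxy)phenyl]-3-{[(tert-butyldiphenylsilyl)oxy]methyl}-4-(methoxycarbonyl)oxolane-4-carboxylic acid F3. Catalytic Cu2O in refluxing MeCN then decarboxylates it well below the Krapcho temperature. A trace of NaOMe in MeOH settles C4 in the trans arrangement, and the route is rejoined at 10.

**Further compounds**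

F1 | step 5 | dimethyl 2-[(2S)-1-[4-(benzyloxy)phenyl]-3-[(tert-butyldiphenylsilyl)oxy]-1-methoxypropan-2-yl]propanedioate | COC(=O)C(C(=O)OC)[C@@H](CO[Si](c1ccccc1)(c1ccccc1)C(C)(C)C)C(OC)c1ccc(OCc2ccccc2)cc1
F2 | step 5 | dimethyl 2-[(2S)-1-[4-(benzyloxy)phenyl]-3-[(tert-butyldiphenylsilyl)oxy]-1-methoxypropan-2-yl]-2-(hydroxymethyl)propanedioate | COC(=O)C(CO)(C(=O)OC)[C@@H](CO[Si](c1ccccc1)(c1ccccc1)C(C)(C)C)C(OC)c1ccc(OCc2ccccc2)cc1
F0 | step 9 | none | none
F3 | step 6 | (2R,3S,4S)-2-[4-(benzyloxy)phenyl]-3-{[(tert-butyldiphenylsilyl)oxy]methyl}-4-(methoxycarbonyl)oxolane-4-carboxylic acid | OC(=O)[C@@]1(C(=O)OC)CO[C@@H](c2ccc(OCc3ccccc3)cc2)[C@@H]1CO[Si](c4ccccc4)(c5ccccc5)C(C)(C)C
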